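**Plan**
- Retrosynthesis: cut the interflavan C4(upper)–C8(lower) bond first (Friedel–Crafts). In the lower unit then cut O1–C8a (aryl ether), C4–C4a (conjugate arylation), the enoate C=C (Wittig) and C2–C3 (glycolate aldol).
- Enabling feature: the lower O1 is an aryl ether oxygen between C8a of ring A and the stereogenic benzylic C2. Closing the lower ring C from the aryl side (O1–C8a) breaks no bond at C2, C3 or C4.
- Forward order: aldol (C2–C3), Wittig (acetate arm), aryl copper addition (ring A onto C4), copper-catalysed closure of the lower ring C, union with the upper flavan at C8, deprotection.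
- Stereochemistry: lower C2/C3 from the (S)-4-benzyloxazolidinone auxiliary (syn aldol); lower C4 by 1,2-induction from the γ-benzyloxy centre (anti addition).
- Upper C2/C3 come from (−)-epicatechin; upper C4 from β-face attack trans to the 3-acetoxy group.

Key step: step 10

Assumption: the SMILES is read as epicatechin-(4β→8)-[4β-(carboxymethyl)epicatechin], lower unit (2R,3R,4S), upper unit (2R,3R,4R); flavan numbering (O1, C2, C3, C4, C4a, C5–C8, C8a) is used for both units.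

**Route**

Step 1
Reactants: 1 5-bromoresorcinol
Product: 2 1,3-bis(benzyloxy)-5-bromobenzene
Conditions: BnBr, K2CO3, DMF, rt
Reagents that add atoms: benzyl bromide, BrCc1ccccc1
Why: Double Williamson etherification (SN2 of the phenoxides on benzyl bromide) should cap both phenols while leaving the aryl bromide untouched.

Step 2
Reactants: 2 1,3-bis(benzyloxy)-5-bromobenzene
Product: 3 1,5-bis(benzyloxy)-3-bromo-2-iodobenzene
Conditions: N-iodosuccinimide, CF3CO2H (10 mol%), MeCN, 0 °C → rt, dark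
Reagents that add atoms: N-iodosuccinimide, O=C1CCC(=O)N1I
Why: Electrophilic aromatic iodination of a resorcinol diether should occur para to one ether and ortho to the other, which here is the carbon next to bromine, in preference to the carbon flanked by both benzyloxy groups.

Step 3
Reactants: 4 (S)-4-benzyloxazolidin-2-one; 5 benzyloxyacetyl chloride
Product: 7 (S)-4-benzyl-3-[2-(benzyloxy)acetyl]oxazolidin-2-one, via N-lithio oxazolidinone 6 (not isolated)
Conditions: n-BuLi, THF, −78 °C; then 5, −78 → 0 °C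
Reagents that add atoms: none
Why: N-Acylation of the lithiated oxazolidinone by the acid chloride is the standard loading of this auxiliary and leaves its stereocentre untouched.

Step 4
Reactants: 7 (S)-4-benzyl-3-[2-(benzyloxy)acetyl]oxazolidin-2-one; 8 3,4-bis(benzyloxy)benzaldehyde
Product: 11 (S)-4-benzyl-3-[(2S,3R)-2-(benzyloxy)-3-[3,4-bis(benzyloxy)phenyl]-3-hydroxypropanoyl]oxazolidin-2-one, via boron enolate 9 (not isolated), via boron aldolate 10 (not isolated)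
Conditions: Bu2BOTf, Et3N, CH2Cl2, −78 → 0 °C; then 8, −78 → 0 °C; then pH 7 buffer, MeOH, 30% H2O2, 0 °C
Reagents that add atoms: none
Why: Evans syn aldol reaction, in which the Z boron enolate adds to the aldehyde through a Zimmerman–Traxler chair on the enolate face away from the benzyl group of the auxiliary, should set the benzyloxy carbon as S and the carbinol carbon as R (syn), the future C3 and C2 of the lower flavan.

Step 5
Reactants: 11 (S)-4-benzyl-3-[(2S,3R)-2-(benzyloxy)-3-[3,4-bis(benzyloxy)phenyl]-3-hydroxypropanoyl]oxazolidin-2-one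
Product: 12 (S)-4-benzyl-3-[(2S,3R)-2-(benzyloxy)-3-[3,4-bis(benzyloxy)phenyl]-3-[(tert-butyldimethylsilyl)oxy]propanoyl]oxazolidin-2-one
Conditions: t-BuMe2SiOTf, 2,6-lutidine, CH2Cl2, −78 → 0 °C
Reagents that add atoms: tert-butyldimethylsilyl triflate, CC(C)(C)[Si](C)(C)OS(=O)(=O)C(F)(F)F
Why: Silylation of the hindered benzylic alcohol with the silyl triflate and a hindered pyridine base is fast at low temperature and avoids the retro-aldol cleavage that stronger bases could cause.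

Step 6
Reactants: 12 (S)-4-benzyl-3-[(2S,3R)-2-(benzyloxy)-3-[3,4-bis(benzyloxy)phenyl]-3-[(tert-butyldimethylsilyl)oxy]propanoyl]oxazolidin-2-one
Product: 13 (2R,3R)-2-(benzyloxy)-3-[3,4-bis(benzyloxy)phenyl]-3-[(tert-butyldimethylsilyl)oxy]propan-1-ol
Conditions: LiBH4, H2O (1 equiv), Et2O, 0 °C
Reagents that add atoms: none
Why: Reductive removal of the auxiliary by borohydride attack on the exocyclic imide carbonyl gives the primary alcohol without touching the two stereocentres and returns the oxazolidinone.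

Step 7
Reactants: 13 (2R,3R)-2-(benzyloxy)-3-[3,4-bis(benzyloxy)phenyl]-3-[(tert-butyldimethylsilyl)oxy]propan-1-ol; 14 tert-butyl (triphenylphosphoranylidene)acetate
Product: 16 tert-butyl (2E,4R,5R)-4-(benzyloxy)-5-[3,4-bis(benzyloxy)phenyl]-5-[(tert-butyldimethylsilyl)oxy]pent-2-enoate, via aldehyde 15 (not isolated)
Conditions: Dess–Martin periodinane, pyridine, CH2Cl2, 0 °C → rt; then 14, rt
Reagents that add atoms: none
Why: Dess–Martin oxidation followed in the same flask by Wittig olefination with a stabilised ylide should give the E enoate, the α-alkoxy aldehyde being consumed before it can epimerise.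

Step 8
Reactants: 3 1,5-bis(benzyloxy)-3-bromo-2-iodobenzene; 16 tert-butyl (2E,4R,5R)-4-(benzyloxy)-5-[3,4-bis(benzyloxy)phenyl]-5-[(tert-butyldimethylsilyl)oxy]pent-2-enoate
Product: 19 tert-butyl (3S,4R,5R)-4-(benzyloxy)-5-[3,4-bis(benzyloxy)phenyl]-3-[2-bromo-4,6-bis(benzyloxy)phenyl]-5-[(tert-butyldimethylsilyl)oxy]pentanoate, via arylmagnesium chloride 17 (not isolated), via silyl ketene acetal 18 (not isolated)
Conditions: 3, i-PrMgCl·LiCl, THF, −40 °C; then CuBr·SMe2 (20 mol%), Me3SiCl, 16, −78 → −30 °C; then aq NH4Cl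
Reagents that add atoms: none
Why: Iodine–magnesium exchange occurs at the C–I bond only, and the copper-catalysed, Me3SiCl-accelerated conjugate addition of the resulting aryl Grignard reagent should place the aryl group anti to the γ-benzyloxy group (modified Felkin–Anh model: γ-hydrogen in the plane of the alkene, C–O bond antiperiplanar to the incoming cuprate), which sets C3 of the pentanoate (future C4) as S.

Step 9
Reactants: 19 tert-butyl (3S,4R,5R)-4-(benzyloxy)-5-[3,4-bis(benzyloxy)phenyl]-3-[2-bromo-4,6-bis(benzyloxy)phenyl]-5-[(tert-butyldimethylsilyl)oxy]pentanoate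
Product: 20 tert-butyl (3S,4R,5R)-4-(benzyloxy)-5-[3,4-bis(benzyloxy)phenyl]-3-[2-bromo-4,6-bis(benzyloxy)phenyl]-5-hydroxypentanoate
Conditions: Bu4NF, AcOH, THF, 0 °C → rt
Reagents that add atoms: none
Why: Fluoride-mediated cleavage of the silyl ether, buffered by acetic acid so that no free alkoxide can lactonise onto the ester, should liberate the C5 hydroxyl (future O1).

Step 10
Reactants: 20 tert-butyl (3S,4R,5R)-4-(benzyloxy)-5-[3,4-bis(benzyloxy)phenyl]-3-[2-bromo-4,6-bis(benzyloxy)phenyl]-5-hydroxypentanoate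
Product: 21 tert-butyl 2-[(2R,3R,4S)-3,5,7-tris(benzyloxy)-2-[3,4-bis(benzyloxy)phenyl]-3,4-dihydro-2H-chromen-4-yl]acetate
Conditions: CuI (20 mol%), 1,10-phenanthroline (40 mol%), Cs2CO3, toluene, 110 °C, degassed
Reagents that add atoms: none
Why: Cs2CO3 deprotonates the benzylic carbinol and the phenanthroline-bound monovalent copper alkoxide inserts into the neighbouring C–Br bond (oxidative addition to a trivalent copper aryl alkoxide), after which reductive elimination forges O1–C8a and returns monovalent copper. The closest known reaction type is the copper-catalysed intramolecular Ullmann-type O-arylation of aryl halides by secondary alcohols that delivers chromans and 2-arylchromans. The lower ring C closes in a 6-exo mode, its six atoms being O1, C2, C3, C4, C4a and C8a with the C–Br bond outside the new ring. No stereocentre is created: the C–O bond at C2 is never broken, so C2 stays R and the syn C2/C3, anti C3/C4 chain maps directly onto the 2,3-cis-3,4-trans flavan. The step needs chemoselectivity for etherification over δ-lactonisation, over closure through another oxygen and over oxidation of the carbinol; the bulky tert-butyl ester resists the alkoxide, O3 is capped as a benzyl ether so that a single hydroxyl is present, and copper, unlike palladium, has little tendency toward β-hydride elimination from the alkoxide.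

Step 11
Reactants: 22 (−)-epicatechin
Product: 23 5,7,3',4'-tetra-O-benzyl-(−)-epicatechin
Conditions: BnBr, K2CO3, DMF, 0 °C → rt, argon
Reagents that add atoms: benzyl bromide, BrCc1ccccc1
Why: Williamson etherification under carbonate is selective for the four phenols because the C3 alcohol is far less acidic.

Step 12
Reactants: 23 5,7,3',4'-tetra-O-benzyl-(−)-epicatechin
Product: 24 3-O-acetyl-5,7,3',4'-tetra-O-benzyl-(−)-epicatechin
Conditions: Ac2O, pyridine, DMAP (5 mol%), CH2Cl2, rt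
Reagents that add atoms: acetic anhydride, CC(=O)OC(C)=O
Why: DMAP-catalysed acylation of the secondary alcohol installs the 3-acetate that later shields the α face and directs 3,4-trans substitution.

Step 13
Reactants: 24 3-O-acetyl-5,7,3',4'-tetra-O-benzyl-(−)-epicatechin
Product: 25 (2R,3R,4S)-3-acetoxy-5,7-bis(benzyloxy)-2-[3,4-bis(benzyloxy)phenyl]-4-(2-ethoxyethoxy)chroman
Conditions: DDQ, 2-ethoxyethanol, CH2Cl2, rt
Reagents that add atoms: 2-ethoxyethanol, CCOCCO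
Why: Benzylic oxidation by DDQ (hydride abstraction from C4 to a cation stabilised by the 5,7-dialkoxy ring A and O1) and capture by the alcohol from the β face, opposite the C2 aryl and C3 acetoxy groups, should give the 4β ether with C4 as S.

Step 14
Reactants: 21 tert-butyl 2-[(2R,3R,4S)-3,5,7-tris(benzyloxy)-2-[3,4-bis(benzyloxy)phenyl]-3,4-dihydro-2H-chromen-4-yl]acetate; 25 (2R,3R,4S)-3-acetoxy-5,7-bis(benzyloxy)-2-[3,4-bis(benzyloxy)phenyl]-4-(2-ethoxyethoxy)chroman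
Product: 26 tert-butyl 2-[(2R,3R,4S)-8-[(2R,3R,4R)-3-acetoxy-5,7-bis(benzyloxy)-2-[3,4-bis(benzyloxy)phenyl]chroman-4-yl]-3,5,7-tris(benzyloxy)-2-[3,4-bis(benzyloxy)phenyl]chroman-4-yl]acetate
Conditions: Me3SiOTf (0.5 equiv), CH2Cl2, −78 °C, 21 in twofold excess (surplus recovered); then Et3N
Reagents that add atoms: none
Why: Lewis acid ionisation of the C4 ether gives a benzylic cation that undergoes Friedel–Crafts alkylation at C8 of 21, the position between O1 and the 7-benzyloxy group that is the most reactive site of benzylated flavans, and attack on the β face anti to the C2 aryl and the participating 3-acetoxy group sets the upper C4 as R (4β→8).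

Step 15
Reactants: 26 tert-butyl 2-[(2R,3R,4S)-8-[(2R,3R,4R)-3-acetoxy-5,7-bis(benzyloxy)-2-[3,4-bis(benzyloxy)phenyl]chroman-4-yl]-3,5,7-tris(benzyloxy)-2-[3,4-bis(benzyloxy)phenyl]chroman-4-yl]acetate
Product: 28 2-[(2R,3R,4S)-8-[(2R,3R,4R)-3-acetoxy-5,7-bis(benzyloxy)-2-[3,4-bis(benzyloxy)phenyl]chroman-4-yl]-3,5,7-tris(benzyloxy)-2-[3,4-bis(benzyloxy)phenyl]chroman-4-yl]acetic acid, via trimethylsilyl ester 27 (not isolated)
Conditions: Me3SiOTf, 2,6-lutidine, CH2Cl2, 0 °C → rt; then H2O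
Reagents that add atoms: none
Why: Silyl triflate-mediated tert-butyl ester cleavage (O-silylation, loss of the tert-butyl cation as 2-methylpropene, hydrolysis of the silyl ester on work-up) under lutidine buffering should spare the benzyl ethers, the acetate and the acid-sensitive interflavan bond.

Step 16
Reactants: 28 2-[(2R,3R,4S)-8-[(2R,3R,4R)-3-acetoxy-5,7-bis(benzyloxy)-2-[3,4-bis(benzyloxy)phenyl]chroman-4-yl]-3,5,7-tris(benzyloxy)-2-[3,4-bis(benzyloxy)phenyl]chroman-4-yl]acetic acid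
Product: 29 2-[(2R,3R,4S)-3,5,7-tris(benzyloxy)-8-[(2R,3R,4R)-5,7-bis(benzyloxy)-2-[3,4-bis(benzyloxy)phenyl]-3-hydroxychroman-4-yl]-2-[3,4-bis(benzyloxy)phenyl]chroman-4-yl]acetic acid
Conditions: LiOH, THF/H2O, rt → 40 °C; then 1 M HCl to pH 3
Reagents that add atoms: none
Why: Saponification of the secondary acetate by hydroxide proceeds with acyl–oxygen cleavage, so the C3 configuration of the upper unit is untouched, and benzyl ethers are stable to base.

Step 17
Reactants: 29 2-[(2R,3R,4S)-3,5,7-tris(benzyloxy)-8-[(2R,3R,4R)-5,7-bis(benzyloxy)-2-[3,4-bis(benzyloxy)phenyl]-3-hydroxychroman-4-yl]-2-[3,4-bis(benzyloxy)phenyl]chroman-4-yl]acetic acid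
Product: 30 CNP0190976.1, epicatechin-(4β→8)-[4β-(carboxymethyl)epicatechin]
Conditions: H2 (1 atm), Pd(OH)2/C, THF/MeOH/H2O, rt
Reagents that add atoms: none
Why: Catalytic hydrogenolysis cleaves all nine benzyl ethers in one operation under neutral conditions that leave the interflavan bond, the stereocentres and the free acid intact.

**Compound list**

1 | 5-bromoresorcinol | Oc1cc(O)cc(Br)c1 | starting material
2 | 1,3-bis(benzyloxy)-5-bromobenzene | Brc1cc(OCc2ccccc2)cc(OCc2ccccc2)c1 | intermediate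
3 | 1,5-bis(benzyloxy)-3-bromo-2-iodobenzene | Brc1cc(OCc2ccccc2)cc(OCc2ccccc2)c1I | intermediate
4 | (S)-4-benzyloxazolidin-2-one | O=C1N[C@@H](Cc2ccccc2)CO1 | starting material
5 | benzyloxyacetyl chloride | O=C(Cl)COCc1ccccc1 | starting material
6 | N-lithio (S)-4-benzyloxazolidin-2-one | [Li]N1[C@@H](Cc2ccccc2)COC1=O | intermediate
7 | (S)-4-benzyl-3-[2-(benzyloxy)acetyl]oxazolidin-2-one | O=C(COCc1ccccc1)N1[C@@H](Cc2ccccc2)COC1=O | intermediate
8 | 3,4-bis(benzyloxy)benzaldehyde | O=Cc1ccc(OCc2ccccc2)c(OCc2ccccc2)c1 | starting material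
9 | Z dibutylboron enolate of 7 | CCCCB(CCCC)O/C(=C\OCc1ccccc1)N1[C@@H](Cc2ccccc2)COC1=O | intermediate
10 | O-dibutylboryl aldolate of 11 | O=C(N1[C@@H](Cc2ccccc2)COC1=O)[C@@H](OCc1ccccc1)[C@H](OB(CCCC)CCCC)c1ccc(OCc2ccccc2)c(OCc2ccccc2)c1 | intermediate
11 | (S)-4-benzyl-3-[(2S,3R)-2-(benzyloxy)-3-[3,4-bis(benzyloxy)phenyl]-3-hydroxypropanoyl]oxazolidin-2-one | O=C(N1[C@@H](Cc2ccccc2)COC1=O)[C@@H](OCc1ccccc1)[C@H](O)c1ccc(OCc2ccccc2)c(OCc2ccccc2)c1 | intermediate
12 | (S)-4-benzyl-3-[(2S,3R)-2-(benzyloxy)-3-[3,4-bis(benzyloxy)phenyl]-3-[(tert-butyldimethylsilyl)oxy]propanoyl]oxazolidin-2-one | O=C(N1[C@@H](Cc2ccccc2)COC1=O)[C@@H](OCc1ccccc1)[C@H](O[Si](C)(C)C(C)(C)C)c1ccc(OCc2ccccc2)c(OCc2ccccc2)c1 | intermediate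
13 | (2R,3R)-2-(benzyloxy)-3-[3,4-bis(benzyloxy)phenyl]-3-[(tert-butyldimethylsilyl)oxy]propan-1-ol | OC[C@@H](OCc1ccccc1)[C@H](O[Si](C)(C)C(C)(C)C)c1ccc(OCc2ccccc2)c(OCc2ccccc2)c1 | intermediate
14 | tert-butyl (triphenylphosphoranylidene)acetate | CC(C)(C)OC(=O)C=P(c1ccccc1)(c1ccccc1)c1ccccc1 | starting material
15 | (2S,3R)-2-(benzyloxy)-3-[3,4-bis(benzyloxy)phenyl]-3-[(tert-butyldimethylsilyl)oxy]propanal | O=C[C@@H](OCc1ccccc1)[C@H](O[Si](C)(C)C(C)(C)C)c1ccc(OCc2ccccc2)c(OCc2ccccc2)c1 | intermediate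
16 | tert-butyl (2E,4R,5R)-4-(benzyloxy)-5-[3,4-bis(benzyloxy)phenyl]-5-[(tert-butyldimethylsilyl)oxy]pent-2-enoate | CC(C)(C)OC(=O)/C=C/[C@@H](OCc1ccccc1)[C@H](O[Si](C)(C)C(C)(C)C)c1ccc(OCc2ccccc2)c(OCc2ccccc2)c1 | intermediate
17 | [2-bromo-4,6-bis(benzyloxy)phenyl]magnesium chloride | Cl[Mg]c1c(Br)cc(OCc2ccccc2)cc1OCc1ccccc1 | intermediate
18 | tert-butyl trimethylsilyl ketene acetal of 19 | CC(C)(C)OC(O[Si](C)(C)C)=C[C@@H](c1c(Br)cc(OCc2ccccc2)cc1OCc1ccccc1)[C@@H](OCc1ccccc1)[C@H](O[Si](C)(C)C(C)(C)C)c1ccc(OCc2ccccc2)c(OCc2ccccc2)c1 | intermediate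
19 | tert-butyl (3S,4R,5R)-4-(benzyloxy)-5-[3,4-bis(benzyloxy)phenyl]-3-[2-bromo-4,6-bis(benzyloxy)phenyl]-5-[(tert-butyldimethylsilyl)oxy]pentanoate | CC(C)(C)OC(=O)C[C@@H](c1c(Br)cc(OCc2ccccc2)cc1OCc1ccccc1)[C@@H](OCc1ccccc1)[C@H](O[Si](C)(C)C(C)(C)C)c1ccc(OCc2ccccc2)c(OCc2ccccc2)c1 | intermediate
20 | tert-butyl (3S,4R,5R)-4-(benzyloxy)-5-[3,4-bis(benzyloxy)phenyl]-3-[2-bromo-4,6-bis(benzyloxy)phenyl]-5-hydroxypentanoate | CC(C)(C)OC(=O)C[C@@H](c1c(Br)cc(OCc2ccccc2)cc1OCc1ccccc1)[C@@H](OCc1ccccc1)[C@H](O)c1ccc(OCc2ccccc2)c(OCc2ccccc2)c1 | intermediate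
21 | tert-butyl 2-[(2R,3R,4S)-3,5,7-tris(benzyloxy)-2-[3,4-bis(benzyloxy)phenyl]-3,4-dihydro-2H-chromen-4-yl]acetate | CC(C)(C)OC(=O)C[C@H]1c2c(OCc3ccccc3)cc(OCc3ccccc3)cc2O[C@H](c2ccc(OCc3ccccc3)c(OCc3ccccc3)c2)[C@@H]1OCc1ccccc1 | intermediate
22 | (−)-epicatechin, (2R,3R) | O[C@@H]1Cc2c(O)cc(O)cc2O[C@@H]1c1ccc(O)c(O)c1 | starting material
23 | 5,7,3',4'-tetra-O-benzyl-(−)-epicatechin | O[C@@H]1Cc2c(OCc3ccccc3)cc(OCc3ccccc3)cc2O[C@@H]1c1ccc(OCc2ccccc2)c(OCc2ccccc2)c1 | intermediate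
24 | 3-O-acetyl-5,7,3',4'-tetra-O-benzyl-(−)-epicatechin | CC(=O)O[C@@H]1Cc2c(OCc3ccccc3)cc(OCc3ccccc3)cc2O[C@@H]1c1ccc(OCc2ccccc2)c(OCc2ccccc2)c1 | intermediate
25 | (2R,3R,4S)-3-acetoxy-5,7-bis(benzyloxy)-2-[3,4-bis(benzyloxy)phenyl]-4-(2-ethoxyethoxy)chroman (4β ether, 3,4-trans) | CCOCCO[C@H]1c2c(OCc3ccccc3)cc(OCc3ccccc3)cc2O[C@H](c2ccc(OCc3ccccc3)c(OCc3ccccc3)c2)[C@@H]1OC(C)=O | intermediate
26 | tert-butyl 2-[(2R,3R,4S)-8-[(2R,3R,4R)-3-acetoxy-5,7-bis(benzyloxy)-2-[3,4-bis(benzyloxy)phenyl]chroman-4-yl]-3,5,7-tris(benzyloxy)-2-[3,4-bis(benzyloxy)phenyl]chroman-4-yl]acetate | CC(C)(C)OC(=O)C[C@H]1c2c(OCc3ccccc3)cc(OCc3ccccc3)c([C@H]3c4c(OCc5ccccc5)cc(OCc5ccccc5)cc4O[C@H](c4ccc(OCc5ccccc5)c(OCc5ccccc5)c4)[C@@H]3OC(C)=O)c2O[C@H](c2ccc(OCc3ccccc3)c(OCc3ccccc3)c2)[C@@H]1OCc1ccccc1 | intermediate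
27 | trimethylsilyl ester of 28 | C[Si](C)(C)OC(=O)C[C@H]1c2c(OCc3ccccc3)cc(OCc3ccccc3)c([C@H]3c4c(OCc5ccccc5)cc(OCc5ccccc5)cc4O[C@H](c4ccc(OCc5ccccc5)c(OCc5ccccc5)c4)[C@@H]3OC(C)=O)c2O[C@H](c2ccc(OCc3ccccc3)c(OCc3ccccc3)c2)[C@@H]1OCc1ccccc1 | intermediate
28 | 2-[(2R,3R,4S)-8-[(2R,3R,4R)-3-acetoxy-5,7-bis(benzyloxy)-2-[3,4-bis(benzyloxy)phenyl]chroman-4-yl]-3,5,7-tris(benzyloxy)-2-[3,4-bis(benzyloxy)phenyl]chroman-4-yl]acetic acid | OC(=O)C[C@H]1c2c(OCc3ccccc3)cc(OCc3ccccc3)c([C@H]3c4c(OCc5ccccc5)cc(OCc5ccccc5)cc4O[C@H](c4ccc(OCc5ccccc5)c(OCc5ccccc5)c4)[C@@H]3OC(C)=O)c2O[C@H](c2ccc(OCc3ccccc3)c(OCc3ccccc3)c2)[C@@H]1OCc1ccccc1 | intermediate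
29 | 2-[(2R,3R,4S)-3,5,7-tris(benzyloxy)-8-[(2R,3R,4R)-5,7-bis(benzyloxy)-2-[3,4-bis(benzyloxy)phenyl]-3-hydroxychroman-4-yl]-2-[3,4-bis(benzyloxy)phenyl]chroman-4-yl]acetic acid | OC(=O)C[C@H]1c2c(OCc3ccccc3)cc(OCc3ccccc3)c([C@H]3c4c(OCc5ccccc5)cc(OCc5ccccc5)cc4O[C@H](c4ccc(OCc5ccccc5)c(OCc5ccccc5)c4)[C@@H]3O)c2O[C@H](c2ccc(OCc3ccccc3)c(OCc3ccccc3)c2)[C@@H]1OCc1ccccc1 | intermediate
30 | CNP0190976.1, 2-[(2R,3R,4S)-2-(3,4-dihydroxyphenyl)-8-[(2R,3R,4R)-2-(3,4-dihydroxyphenyl)-3,5,7-trihydroxychroman-4-yl]-3,5,7-trihydroxychroman-4-yl]acetic acid | O=C(O)C[C@H]1c2c(O)cc(O)c([C@H]3c4c(O)cc(O)cc4O[C@H](c4ccc(O)c(O)c4)[C@@H]3O)c2O[C@H](c2ccc(O)c(O)c2)[C@@H]1O | target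

**Step count and risks**

Total steps: 17. Longest linear sequence: 12 steps (steps 3–10, then 14–17).

Steps most likely to fail:

1. Step 8. Transfer of a doubly ortho-substituted aryl group to a moderately electrophilic tert-butyl enoate may be slower than decay of the ortho-bromoaryl magnesium species (aryne formation, protonation), and facial selectivity may erode at the higher temperature needed. The fallback raises the electrophilicity of the acceptor while keeping its E geometry. Setting out from aldehyde 15, Wittig reaction with (triphenylphosphoranylidene)acetaldehyde would give the (2E,4R,5R)-enal F1. Copper-catalysed addition of 17 in the presence of Me3SiCl should give the silyl enol ether F2, hydrolysed on work-up to the β-aryl aldehyde F3. Pinnick oxidation (NaClO2, NaH2PO4, 2-methylbut-2-ene) would give the carboxylic acid F4, and esterification with tert-butyl 2,2,2-trichloroacetimidate comes back to the route at 19.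

2. Step 10. The cesium alkoxide may attack the ester (δ-lactonisation with loss of tert-butoxide) faster than the electron-rich aryl bromide undergoes oxidative addition, and protodebromination may compete. The fallback takes the ester out of play by lowering its oxidation level before ring closure. Setting out from 20, LiAlH4 reduction would give the 1,5-diol F5, and selective silylation of the primary hydroxyl (tert-butyldiphenylsilyl chloride, imidazole) the silyl ether F6. The same CuI/1,10-phenanthroline/Cs2CO3 closure on F6 would give the chroman silyl ether F7, and Bu4NF would release the primary alcohol F8. Oxidation with TEMPO and PhI(OAc)2 in aqueous MeCN would give the chromanylacetic acid F9, and tert-butyl 2,2,2-trichloroacetimidate restores the ester, coming back to the route at 21.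

3. Step 14. The cation may add a second time (the upper ring A of 26 is itself nucleophilic), may attack C6 instead of C8, or the Lewis acid may strip the tert-butyl ester. The fallback replaces hard oxophilic activation by soft thiophilic activation. Setting out from 25, exchange of the 2-ethoxyethoxy group with 2-mercaptobenzothiazole (BF3·OEt2, CH2Cl2, −40 °C) would give the 4β-(benzothiazol-2-ylsulfanyl) donor F10. AgBF4 in THF at 0 °C should ionise F10 in the presence of 21 without a strong Lewis acid, coming back to the route at 26.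

**Further compounds**

F1 | step 8 | (2E,4R,5R)-4-(benzyloxy)-5-[3,4-bis(benzyloxy)phenyl]-5-[(tert-butyldimethylsilyl)oxy]pent-2-enal | O=C/C=C/[C@@H](OCc1ccccc1)[C@H](O[Si](C)(C)C(C)(C)C)c1ccc(OCc2ccccc2)c(OCc2ccccc2)c1
F2 | step 8 | trimethylsilyl enol ether of F3 | C[Si](C)(C)OC=C[C@@H](c1c(Br)cc(OCc2ccccc2)cc1OCc1ccccc1)[C@@H](OCc1ccccc1)[C@H](O[Si](C)(C)C(C)(C)C)c1ccc(OCc2ccccc2)c(OCc2ccccc2)c1
F3 | step 8 | (3S,4R,5R)-4-(benzyloxy)-5-[3,4-bis(benzyloxy)phenyl]-3-[2-bromo-4,6-bis(benzyloxy)phenyl]-5-[(tert-butyldimethylsilyl)oxy]pentanal | O=CC[C@@H](c1c(Br)cc(OCc2ccccc2)cc1OCc1ccccc1)[C@@H](OCc1ccccc1)[C@H](O[Si](C)(C)C(C)(C)C)c1ccc(OCc2ccccc2)c(OCc2ccccc2)c1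
F4 | step 8 | (3S,4R,5R)-4-(benzyloxy)-5-[3,4-bis(benzyloxy)phenyl]-3-[2-bromo-4,6-bis(benzyloxy)phenyl]-5-[(tert-butyldimethylsilyl)oxy]pentanoic acid | OC(=O)C[C@@H](c1c(Br)cc(OCc2ccccc2)cc1OCc1ccccc1)[C@@H](OCc1ccccc1)[C@H](O[Si](C)(C)C(C)(C)C)c1ccc(OCc2ccccc2)c(OCc2ccccc2)c1
F5 | step 10 | (1R,2R,3S)-2-(benzyloxy)-1-[3,4-bis(benzyloxy)phenyl]-3-[2-bromo-4,6-bis(benzyloxy)phenyl]pentane-1,5-diol | OCC[C@@H](c1c(Br)cc(OCc2ccccc2)cc1OCc1ccccc1)[C@@H](OCc1ccccc1)[C@H](O)c1ccc(OCc2ccccc2)c(OCc2ccccc2)c1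
F6 | step 10 | (1R,2R,3S)-2-(benzyloxy)-1-[3,4-bis(benzyloxy)phenyl]-3-[2-bromo-4,6-bis(benzyloxy)phenyl]-5-[(tert-butyldiphenylsilyl)oxy]pentan-1-ol | CC(C)(C)[Si](OCC[C@@H](c1c(Br)cc(OCc2ccccc2)cc1OCc1ccccc1)[C@@H](OCc1ccccc1)[C@H](O)c1ccc(OCc2ccccc2)c(OCc2ccccc2)c1)(c1ccccc1)c1ccccc1
F7 | step 10 | (2R,3R,4S)-3,5,7-tris(benzyloxy)-2-[3,4-bis(benzyloxy)phenyl]-4-[2-[(tert-butyldiphenylsilyl)oxy]ethyl]chroman | CC(C)(C)[Si](OCC[C@H]1c2c(OCc3ccccc3)cc(OCc3ccccc3)cc2O[C@H](c2ccc(OCc3ccccc3)c(OCc3ccccc3)c2)[C@@H]1OCc1ccccc1)(c1ccccc1)c1ccccc1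
F8 | step 10 | 2-[(2R,3R,4S)-3,5,7-tris(benzyloxy)-2-[3,4-bis(benzyloxy)phenyl]chroman-4-yl]ethanol | OCC[C@H]1c2c(OCc3ccccc3)cc(OCc3ccccc3)cc2O[C@H](c2ccc(OCc3ccccc3)c(OCc3ccccc3)c2)[C@@H]1OCc1ccccc1
F9 | step 10 | 2-[(2R,3R,4S)-3,5,7-tris(benzyloxy)-2-[3,4-bis(benzyloxy)phenyl]chroman-4-yl]acetic acid | OC(=O)C[C@H]1c2c(OCc3ccccc3)cc(OCc3ccccc3)cc2O[C@H](c2ccc(OCc3ccccc3)c(OCc3ccccc3)c2)[C@@H]1OCc1ccccc1
F10 | step 14 | (2R,3S,4S)-3-acetoxy-4-(1,3-benzothiazol-2-ylsulfanyl)-5,7-bis(benzyloxy)-2-[3,4-bis(benzyloxy)phenyl]chroman (4β thioether) | S(c1nc2ccccc2s1)[C@H]1c2c(OCc3ccccc3)cc(OCc3ccccc3)cc2O[C@H](c2ccc(OCc3ccccc3)c(OCc3ccccc3)c2)[C@@H]1OC(C)=O
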